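Isomerisation moves material between target and isomer of the product without changing [target]+[isomer of the product], and at this fixed temperature its balance point is a target share of 25.0%. That share is the zero of our scale.

| setting | Thursday's | Tuesday's | Friday's | Sunday's |
|---|---|---|---|---|
| acidic substrate | 0.40 M | 0.40 M (fed, over 2.50 min) | 0.40 M | 0.40 M |
| free base | 0.320 M | 0.320 M | 0.320 M | 0.320 M |
| electrophile | 0.720 M | 0.720 M | 0.720 M | 0.720 M (fed, over 2.50 min) |
| remark | a single well-mixed tank run continuously and read at steady state, 2.5 min in it on average | a stirred flask in which acidic substrate is dosed at a steady rate over 2.50 min without added volume, worked up at 2.5 min | a closed flask charged with all of it at once and left for 2.5 min | a stirred flask in which electrophile is dosed at a steady rate over 2.50 min without added volume, worked up at 2.5 min |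
| time |  | 2.5 min | 2.5 min | 2.5 min |

    acidic substrate + free base ⇌ protonated base + anion, settled at all times (K1 = 1.4)
    electrophile + anion → target (k2 = 0.995 L mol⁻¹ s⁻¹)
    target ⇌ isomer of the product (K3 = 3.0, k3 = 0.00380 s⁻¹)

- the stated concentrations are those of everything mixed, before any reaction; amounts are the same in each set-up
- the feed brings no volume worth counting
- run time (Tuesday's): 2.5 min

* order of the set-ups by the share of target in all that became target or isomer of the product, at the outlet or at the end, highest first (Thursday's / Tuesday's / Friday's / Sunday's)
* share of target in all that became target or isomer of the product, at the outlet or at the end, Thursday's
* share of target in all that became target or isomer of the product, at the outlet or at the end, Tuesday's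
* share of target in all that became target or isomer of the product, at the outlet or at the end, Friday's
* share of target in all that became target or isomer of the product, at the outlet or at the end, Sunday's

Free base is the limiting reagent at 0.320 M, so [target]+[isomer of the product] cannot pass that figure. The carried quantity is the relaxation rate, the forward constant plus the back constant, 0.304 min⁻¹. By it, target of a given age keeps the exponential of minus rate times age of its height above zero.

Two of us disputed what this means. The first held that a vessel touches neither the equilibrium constant nor the rate, so the four set-ups should read alike on one clock started at mixing, at 60.1%. The second held that each portion of target starts its own clock at formation, so the share measures age.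

My own reckoning follows the second view. In Tuesday's flask the dosed acidic substrate matches the free base after 2.00 min. If target forms evenly over that stretch, ages run from 30.0 s to 150 s, and averaging the exponential over them gives 73.3%. Thursday's tank has exponentially spread ages, whose mean memory is one over one plus rate times residence time, which gives 67.6%. Sunday's flask I did not reckon this way.

The forecast took the second side, reckoning with “age is the time since formation”. It gave Tuesday's > Sunday's > Thursday's > Friday's, with 74.6% for Tuesday's, above my figure, then 70.2% for Sunday's, 67.6% for Thursday's and 60.9% for Friday's.

The simulation gives Tuesday's > Sunday's > Thursday's > Friday's, at 74.5%, 70.2%, 67.6% and 60.9% in that order. The vessels part, so the second view stands, and the forecast holds. The first view keeps the long run: at 25.0 min, Tuesday's flask reads 25.1% and Friday's 25.0%.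

The short time given is the main reason that Friday's flask reads 60.9% and not the 25.0% it shows at ten times as long. Friday's reading of 60.9% puts its target, at rate 0.304 min⁻¹, at a mean age of 146 s, so formed about 4.39 s after mixing. Friday's flask read at 40 s then holds target of age 35.6 s, which by the rule makes 87.6%, and its simulated share is 87.6%.

Its constants come from no measurement; no experiment stands behind them.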